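**Retrosynthetic overview**

1. Target 19 ⇐ removal of four MOM acetals and oxidation of the C4 carbinol ⇐ (2S,4S)-flavan-4-ol 17.
2. 17 ⇐ O1–C8a aryl ether closure of ring C ⇐ anti-(1S,3S)-1,3-diol 16, which carries Br on the ring A carbon that becomes C8a. The strategy rests on one feature: O1 is the only link between the stereocentre C2 and the aromatic carbon C8a of ring A, so ring C can be closed from the aromatic end and the benzylic C2–O bond is never broken.
3. 16 ⇐ 1,3-anti reduction (C4) and asymmetric transfer hydrogenation (C2) ⇐ 1,3-diketone 14 ⇐ aldol (C2–C3 bond) and oxidation ⇐ acetophenone 11 + aldehyde 8.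
4. 11 ⇐ 5-bromoresorcinol (C-acetylation, MOM protection). 8 ⇐ 3-bromo-4,5-dihydroxybenzaldehyde (MOM, acetal, arylcopper alkylation with geranyl bromide forming C5'–C1'').
5. Ring order: rings A and B are bought as benzene rings; ring C is the only ring formed, in step 10.

Key step: step 10

Remark: flavan numbering (O1, C2, C3, C4, C4a, C8a, primed numbers for ring B) is used for the open-chain intermediates as well; "geranyl" is (2E)-3,7-dimethylocta-2,6-dien-1-yl; MOM is methoxymethyl.
Assumption: C-acetylation of 5-bromoresorcinol is taken to follow the course known for orcinol, at the ring carbon between OH and Br.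
Remark: the C4 carbinol configuration (anti, 4S) is set only so that single diastereomers are handled; it is removed in step 11.

**Route**

Step 1
Reactants: 1 3-bromo-4,5-dihydroxybenzaldehyde
Product: 2 3-bromo-4,5-bis(methoxymethoxy)benzaldehyde
Conditions: MOMCl, K2CO3, acetone, reflux
Reagents that add atoms: chloromethyl methyl ether (MOMCl), COCCl
Why: Williamson-type O-alkylation of both phenols (MOM protection) gives acetals that should survive organolithium, enolate, hydride and hot carbonate conditions and leave in mild acid.

Step 2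
Reactants: 2 3-bromo-4,5-bis(methoxymethoxy)benzaldehyde
Product: 3 1-bromo-5-(dimethoxymethyl)-2,3-bis(methoxymethoxy)benzene
Conditions: HC(OMe)3, MeOH, PPTS (cat.), rt; Et3N quench
Reagents that add atoms: trimethyl orthoformate, COC(OC)OC; methanol, CO
Why: Acid-catalysed acetalisation driven by the orthoformate as water scavenger masks the aldehyde against the organolithium of step 3, and the weak acid PPTS at room temperature should not exchange the aryl MOM acetals.

Step 3
Reactants: 3 1-bromo-5-(dimethoxymethyl)-2,3-bis(methoxymethoxy)benzene; 4 geranyl bromide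
Product: 8 3-geranyl-4,5-bis(methoxymethoxy)benzaldehyde, via aryllithium 5 (not isolated), via arylcopper 6 (not isolated), via geranylated dimethyl acetal 7 (not isolated)
Conditions: n-BuLi, THF, −78 °C; CuBr·SMe2, −78 to −40 °C; 4, −78 to 0 °C; then 1 M aq. HCl, THF, rt
Reagents that add atoms: water, O
Why: Bromine–lithium exchange and transmetalation give an arylcopper that alkylates the primary allylic bromide in SN2 fashion (copper-mediated allylic substitution), which should keep the E alkene and avoid the branched SN2' product, and the dilute-acid work-up hydrolyses the dimethyl acetal far faster than the aryl MOM acetals.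

Step 4
Reactants: 9 5-bromoresorcinol
Product: 10 1-(2-bromo-4,6-dihydroxyphenyl)ethan-1-one
Conditions: AcOH, ZnCl2, 140 °C; aq. HCl work-up
Reagents that add atoms: acetic acid, CC(=O)O
Why: Nencki-type Friedel–Crafts acylation should occur para to one hydroxyl and ortho to the other, at the carbon between OH and Br, as orcinol gives orcacetophenone, and any isomer acylated between the two hydroxyls would be removed by chromatography.

Step 5
Reactants: 10 1-(2-bromo-4,6-dihydroxyphenyl)ethan-1-one
Product: 11 1-[2-bromo-4,6-bis(methoxymethoxy)phenyl]ethan-1-one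
Conditions: MOMCl, K2CO3, acetone, reflux
Reagents that add atoms: chloromethyl methyl ether (MOMCl), COCCl
Why: Williamson-type O-alkylation (MOM protection) of both phenols, the hydroxyl next to the acetyl group being only weakly chelated because the ortho bromine twists the carbonyl out of the ring plane.

Step 6
Reactants: 11 1-[2-bromo-4,6-bis(methoxymethoxy)phenyl]ethan-1-one; 8 3-geranyl-4,5-bis(methoxymethoxy)benzaldehyde
Product: 13 racemic 1-[2-bromo-4,6-bis(methoxymethoxy)phenyl]-3-[3-geranyl-4,5-bis(methoxymethoxy)phenyl]-3-hydroxypropan-1-one, via lithium enolate 12 (not isolated)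
Conditions: LiN(iPr)2, THF, −78 °C; 8, −78 °C; sat. aq. NH4Cl at −78 °C
Reagents that add atoms: none
Why: Directed aldol addition of the preformed lithium enolate to the non-enolisable aldehyde at low temperature forms the C2–C3 bond, and the carbinol is left racemic on purpose because it is oxidised in step 7.

Step 7
Reactants: 13 racemic aldol
Product: 14 1-[2-bromo-4,6-bis(methoxymethoxy)phenyl]-3-[3-geranyl-4,5-bis(methoxymethoxy)phenyl]propane-1,3-dione
Conditions: Dess–Martin periodinane, CH2Cl2, 0 °C to rt
Reagents that add atoms: none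
Why: Dess–Martin oxidation of the β-hydroxy ketone to the β-diketone removes the racemic stereocentre so that it can be reset under catalyst control.

Step 8
Reactants: 14 1,3-diketone
Product: 15 (3S)-1-[2-bromo-4,6-bis(methoxymethoxy)phenyl]-3-[3-geranyl-4,5-bis(methoxymethoxy)phenyl]-3-hydroxypropan-1-one
Conditions: RuCl[(S,S)-TsDPEN](p-cymene) (2 mol%), HCO2H/Et3N (5:2), DMF, 30 °C
Reagents that add atoms: none
Why: Noyori–Ikariya asymmetric transfer hydrogenation should reduce the unhindered carbonyl conjugated to ring B, the ring A carbonyl being shielded by its two ortho substituents (Br and OMOM), and the (S,S) ligand delivers hydride to the same face as in the reduction of acetophenone to (S)-1-phenylethanol, which sets C2 as S (any over-reduced diol would carry the same C2 configuration and be taken on through step 9).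

Step 9
Reactants: 15 (3S)-β-hydroxy ketone
Product: 16 (1S,3S)-1-[2-bromo-4,6-bis(methoxymethoxy)phenyl]-3-[3-geranyl-4,5-bis(methoxymethoxy)phenyl]propane-1,3-diol
Conditions: Me4NBH(OAc)3, MeCN/AcOH (1:1), −30 to 0 °C
Reagents that add atoms: none
Why: Evans–Saksena reduction, in which the C2 hydroxyl exchanges an acetate on boron and delivers hydride intramolecularly through a chair-like six-membered transition state, should set the new C4 stereocentre 1,3-anti to C2 (4S).

Step 10
Reactants: 16 (1S,3S)-1,3-diol
Product: 17 (2S,4S)-2-[3-geranyl-4,5-bis(methoxymethoxy)phenyl]-5,7-bis(methoxymethoxy)chroman-4-ol (2,4-cis flavan-4-ol)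
Conditions: CuI (10 mol%), 3,4,7,8-tetramethyl-1,10-phenanthroline (20 mol%), Cs2CO3, toluene, 110 °C, degassed
Reagents that add atoms: none
Why: Cs2CO3 forms the alkoxides, the phenanthroline-bound monovalent copper alkoxide of the C2 oxygen adds oxidatively into the neighbouring C8a–Br bond, and C–O reductive elimination from the trivalent copper aryl alkoxide forms O1–C8a; the closest known reaction type is the Ullmann-type intramolecular etherification of ortho-bromoaryl propanols to chromans. Ring C closes in a 6-exo manner at the aromatic sp2 carbon, the bromide leaving outside the new ring. No stereocentre is created, and because neither the C2–O nor the C4–O bond is broken the (1S,3S) diol should become the (2S,4S) flavan-4-ol. Chemoselectivity between the two hydroxyls is secured by ring size, since the C4 oxygen could only close a four-membered ring. Retention at C2 is secured by the absence of a carbonyl, so neither retro-aldol cleavage nor elimination to a chalcone and re-addition is open under the hot base. Copper is chosen so that C–O coupling beats hydrodebromination, since copper alkoxides are little prone to β-hydride loss, whereas with palladium the C4 alkoxide could form a five-membered palladacycle and give up its hydride.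

Step 11
Reactants: 17 (2S,4S)-flavan-4-ol
Product: 18 (2S)-2-[3-geranyl-4,5-bis(methoxymethoxy)phenyl]-5,7-bis(methoxymethoxy)chroman-4-one
Conditions: Dess–Martin periodinane, pyridine, CH2Cl2, 0 °C to rt
Reagents that add atoms: none
Why: Dess–Martin oxidation of the benzylic C4 carbinol under buffered, non-basic conditions removes the C4 stereocentre without touching the MOM acetals, the trisubstituted alkenes or the base-sensitive C2–O1 bond.

Step 12
Reactants: 18 (2S)-tetra-O-MOM flavanone
Product: 19 Isonymphaeol B
Conditions: HCl (ca. 1 M in MeOH), 40 °C, stopped at full conversion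
Reagents that add atoms: none
Why: Acid-catalysed acetal exchange with methanol (transacetalisation to dimethoxymethane) should free the four phenols under conditions too mild for hydration or cyclisation of the geranyl alkenes, and C2 is not epimerised because no base is present.

**Compound list**

1 | 3-bromo-4,5-dihydroxybenzaldehyde | O=Cc1cc(O)c(O)c(Br)c1 | starting material
2 | 3-bromo-4,5-bis(methoxymethoxy)benzaldehyde | O=Cc1cc(OCOC)c(OCOC)c(Br)c1 | intermediate
3 | 1-bromo-5-(dimethoxymethyl)-2,3-bis(methoxymethoxy)benzene | COC(OC)c1cc(OCOC)c(OCOC)c(Br)c1 | intermediate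
4 | geranyl bromide, (2E)-1-bromo-3,7-dimethylocta-2,6-diene | CC(C)=CCC/C(C)=C/CBr | starting material
5 | [5-(dimethoxymethyl)-2,3-bis(methoxymethoxy)phenyl]lithium | COC(OC)c1cc(OCOC)c(OCOC)c([Li])c1 | intermediate
6 | [5-(dimethoxymethyl)-2,3-bis(methoxymethoxy)phenyl]copper (ArCu, monovalent copper) | COC(OC)c1cc(OCOC)c(OCOC)c([Cu])c1 | intermediate
7 | 5-(dimethoxymethyl)-1-geranyl-2,3-bis(methoxymethoxy)benzene | CC(C)=CCC/C(C)=C/Cc1cc(C(OC)OC)cc(OCOC)c1OCOC | intermediate
8 | 3-geranyl-4,5-bis(methoxymethoxy)benzaldehyde | CC(C)=CCC/C(C)=C/Cc1cc(C=O)cc(OCOC)c1OCOC | intermediate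
9 | 5-bromoresorcinol | Oc1cc(O)cc(Br)c1 | starting material
10 | 1-(2-bromo-4,6-dihydroxyphenyl)ethan-1-one | CC(=O)c1c(O)cc(O)cc1Br | intermediate
11 | 1-[2-bromo-4,6-bis(methoxymethoxy)phenyl]ethan-1-one | CC(=O)c1c(Br)cc(OCOC)cc1OCOC | intermediate
12 | lithium 1-[2-bromo-4,6-bis(methoxymethoxy)phenyl]ethen-1-olate | C=C(O[Li])c1c(Br)cc(OCOC)cc1OCOC | intermediate
13 | racemic 1-[2-bromo-4,6-bis(methoxymethoxy)phenyl]-3-[3-geranyl-4,5-bis(methoxymethoxy)phenyl]-3-hydroxypropan-1-one | CC(C)=CCC/C(C)=C/Cc1cc(C(O)CC(=O)c2c(Br)cc(OCOC)cc2OCOC)cc(OCOC)c1OCOC | intermediate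
14 | 1-[2-bromo-4,6-bis(methoxymethoxy)phenyl]-3-[3-geranyl-4,5-bis(methoxymethoxy)phenyl]propane-1,3-dione | CC(C)=CCC/C(C)=C/Cc1cc(C(=O)CC(=O)c2c(Br)cc(OCOC)cc2OCOC)cc(OCOC)c1OCOC | intermediate
15 | (3S)-1-[2-bromo-4,6-bis(methoxymethoxy)phenyl]-3-[3-geranyl-4,5-bis(methoxymethoxy)phenyl]-3-hydroxypropan-1-one | CC(C)=CCC/C(C)=C/Cc1cc([C@@H](O)CC(=O)c2c(Br)cc(OCOC)cc2OCOC)cc(OCOC)c1OCOC | intermediate
16 | (1S,3S)-1-[2-bromo-4,6-bis(methoxymethoxy)phenyl]-3-[3-geranyl-4,5-bis(methoxymethoxy)phenyl]propane-1,3-diol (anti) | CC(C)=CCC/C(C)=C/Cc1cc([C@@H](O)C[C@H](O)c2c(Br)cc(OCOC)cc2OCOC)cc(OCOC)c1OCOC | intermediate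
17 | (2S,4S)-2-[3-geranyl-4,5-bis(methoxymethoxy)phenyl]-5,7-bis(methoxymethoxy)chroman-4-ol | CC(C)=CCC/C(C)=C/Cc1cc([C@@H]2C[C@H](O)c3c(OCOC)cc(OCOC)cc3O2)cc(OCOC)c1OCOC | intermediate
18 | (2S)-2-[3-geranyl-4,5-bis(methoxymethoxy)phenyl]-5,7-bis(methoxymethoxy)chroman-4-one | CC(C)=CCC/C(C)=C/Cc1cc([C@@H]2CC(=O)c3c(OCOC)cc(OCOC)cc3O2)cc(OCOC)c1OCOC | intermediate
19 | Isonymphaeol B, (2S)-2-(3-geranyl-4,5-dihydroxyphenyl)-5,7-dihydroxychroman-4-one | CC(C)=CCC/C(C)=C/Cc1cc([C@@H]2CC(=O)c3c(O)cc(O)cc3O2)cc(O)c1O | target

**Step count and risks**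

Total step count: 12. Longest linear sequence: 10 steps (1, 2, 3, 6, 7, 8, 9, 10, 11, 12).

Steps most likely to fail:

Step 10. The copper may be held as an unreactive chelate by the 1,3-diolate, or reduction of the C–Br bond may outrun C–O bond formation, so that the ring does not close. The fallback closes the same O1–C8a bond without a transition metal, by elimination–addition. It sets out from 16: treatment with an excess of lithium 2,2,6,6-tetramethylpiperidide in THF, −78 to 0 °C, forms the dilithium dialkoxide, lithiates the ring A C–H between Br and OMOM and expels LiBr to give the aryne F1. The C2 alkoxide should add to the aryne carbon C8a, which is the only position that gives a six-membered ring and is also the carbon remote from the neighbouring alkoxy group, the site 3-alkoxyarynes prefer. Protonation on work-up returns the route at 17, again with the C2–O bond untouched.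

Step 8. The catalyst may fail to discriminate between the two carbonyls, or may stall through chelation of ruthenium by the enolised diketone, which would leave C2 unset or set by the wrong reagent. The fallback sets C2 by asymmetric epoxidation instead of ketone reduction. It sets out from 8 and 11: Claisen–Schmidt condensation (KOH, EtOH, rt) gives the (E)-chalcone F2. Juliá–Colonna epoxidation (poly-D-leucine, urea–H2O2, DBU, THF; the antipode of the catalyst that converts chalcone into its (2R,3S)-epoxide) should give the (2S,3R)-epoxy ketone F3, and the isolated geranyl alkenes are inert to the nucleophilic oxidant. Reductive cleavage of the Cα–O bond with sodium phenylselenide ((PhSe)2, NaBH4, EtOH, then AcOH, 0 °C) keeps the Cβ–O bond and returns the route at 15.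

Step 12. Protic acid may drive cyclisation of the geranyl chain onto the freed 4'-hydroxyl or onto its own distal alkene, and ring opening and re-closure of the flavanone may erode C2. The fallback removes the acetals by Lewis-acid silyl transfer in a buffered aprotic medium. It sets out from 18: TMSOTf and 2,2'-bipyridyl in CH2Cl2 at 0 °C should convert the four aryl MOM ethers into the tetrakis(trimethylsilyl) ether F4, and addition of water at rt hydrolyses the aryl silyl ethers at near-neutral pH, returning the route at 19.

**Further compounds**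

F1 | step 10 | aryne from 16 as its dilithium dialkoxide (C8–C8a aryne) | CC(C)=CCC/C(C)=C/Cc1cc([C@@H](O[Li])C[C@H](O[Li])C2=C(OCOC)C=C(OCOC)C#C2)cc(OCOC)c1OCOC
F2 | step 8 | (2E)-1-[2-bromo-4,6-bis(methoxymethoxy)phenyl]-3-[3-geranyl-4,5-bis(methoxymethoxy)phenyl]prop-2-en-1-one | CC(C)=CCC/C(C)=C/Cc1cc(/C=C/C(=O)c2c(Br)cc(OCOC)cc2OCOC)cc(OCOC)c1OCOC
F3 | step 8 | [2-bromo-4,6-bis(methoxymethoxy)phenyl]{(2S,3R)-3-[3-geranyl-4,5-bis(methoxymethoxy)phenyl]oxiran-2-yl}methanone | CC(C)=CCC/C(C)=C/Cc1cc([C@H]3O[C@@H]3C(=O)c2c(Br)cc(OCOC)cc2OCOC)cc(OCOC)c1OCOC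
F4 | step 12 | (2S)-2-[3-geranyl-4,5-bis(trimethylsilyloxy)phenyl]-5,7-bis(trimethylsilyloxy)chroman-4-one | CC(C)=CCC/C(C)=C/Cc1cc([C@@H]2CC(=O)c3c(O[Si](C)(C)C)cc(O[Si](C)(C)C)cc3O2)cc(O[Si](C)(C)C)c1O[Si](C)(C)C
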